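In a one-step picture, free monomer decays by a single first-order loss and there are no chains to count, yet the question is a length.

| setting | west | flask |
|---|---|---|
| free monomer | 0.75 M | 0.75 M |
| initiator | 5 mol% | 2.5 mol% |
| remark | run made earlier |  |
| time |  | 6.0 h |

west run (percent of the free monomer charged)

| time / min | monomer in chains / % | free monomer / % |
|---|---|---|
| 10.0 | 3.7 | 95.9 |
| 25.0 | 5.2 | 92.6 |
| 50.0 | 11.0 | 88.4 |
| 80.0 | 18.5 | 81.1 |
| 120 | 25.6 | 74.6 |

(readings scatter by 1 percentage point)

- the average divides the monomer in chains by the number of chains begun, living and dead together
- the numbers in the tables scatter by 1 percentage point (one standard deviation)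
- the earlier runs do not show the number of chains; that part of a forecast is a guess
- no earlier run changes the charge of initiator; that part of a forecast is a guess

- whether the average number of monomer units in a chain (chains begun, living or dead) reaches 5.0 by 6.0 h (yes / no)
- average number of monomer units in a chain (chains begun, living or dead) at 6.0 h

I reckon that length from two amounts, the free monomer charged and the initiator charged. On my guess that each initiator begins one chain, their ratio (the monomer-to-initiator ratio) is the target length of this flask, and once the initiator has begun its chains, the average length is the target length times the reacted share.

target length = c(free monomer) / c(initiator) = 40.0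

West leaves 74.6% of its free monomer after 120 min, which reads as a first-order constant:

k = 0.00244 min⁻¹

My second guess is that the rate follows the initiator, so the flask, with half of west's loading, reaches at 6.0 h:

reacted share = 35.6%

length = 14.2

A length of 5.0 needs a reacted share of 12.5%, less than my share, so I say yes.

The forecast says yes and 16, above my figure, on the same guess: “If every initiator starts one chain”.

The flask gives yes and 16.0.

    free monomer + initiator → living end + monomer in chains (k = 7.50 × 10⁻⁴ L mol⁻¹ s⁻¹)
    free monomer + living end → monomer in chains + living end, rate k2*[living end]*[free monomer] (k = 0.00130 L mol⁻¹ s⁻¹)
    2 initiator → spent initiator (k = 3.70 × 10⁻⁴ L mol⁻¹ s⁻¹)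

The flask's chains average 16.0 units at 6.0 h, with the living end at 0.0185 M against 0.0188 M of initiator charged. Free monomer left at that time is 61%, and the target length times the reacted share, which is one minus that, reads 15.8. If the free monomer falls by that same factor again, the target length gives 25.3, and the flask run for twice the time stands at 25.9.

Readings and results are simulated on assumed constants.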